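I start from a small charge of X, put into a flask at one moment, and I ask what fraction of it is still X later. Here J dissolves to Q, Q goes to X and back, X goes to Z and back, and Q is also taken by G.

common to all: J 1.5 M; G 0.450 M; time 2.5 d

|  | temperature |
|---|---|
| south | 5 °C |
| north | −25 °C |
| west | 65 °C |
| east | 35 °C |

1. the flask with the highest share of X in all that became X or Z ("all alike" if they lie within 1.5 percentage points) (south / north / west / east / all alike)
2. share of X in all that became X or Z, south
3. share of X in all that became X or Z, north
4. share of X in all that became X or Z, west
5. share of X in all that became X or Z, east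

- given per volume of solution although it is solid: J
- at 5 °C the constants are as listed, elsewhere as the activation energies and enthalpies make them
- at the start none of J is in solution
- what has only dissolved of J counts as not reacted

    Q ⇌ X (K1 = 0.14, k1 = 2.7 × 10⁻⁵ s⁻¹, Ea1 = 94.0 kJ mol⁻¹, ΔH1 = 12.0 kJ mol⁻¹)
    X ⇌ Z (K2 = 15, k2 = 9.2 × 10⁻⁶ s⁻¹, Ea2 = 94.0 kJ mol⁻¹, ΔH2 = −67.0 kJ mol⁻¹)
    Q + G → Q.G (k3 = 7.5 × 10⁻⁶ M⁻¹ s⁻¹, Ea3 = 69.0 kJ mol⁻¹)
    J ⇌ Q, rate k4*(cs4 - [Q]) while solid is left; crystals form when [Q] > cs4 (cs4 = 1.1 M, k4 = 5.2 × 10⁻⁶ s⁻¹)
    (constants at 5 °C)

Z also returns to X, and the charge of X doesn't fade to nothing. It falls towards a rest share, one over one plus the equilibrium constant, and in south, with 15, that is 6.25%. The excess above this rest share shrinks at the forward constant 9.2 × 10⁻⁶ s⁻¹ plus the back constant, together 0.848 d⁻¹, which is a relaxation half-life of 0.818 d.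

Now two extremes for south. If all X appeared at the first instant, it has aged the whole 2.5 d, and the share is 17.5%. If all X appeared at the last instant, none has aged, and the share is 100%. South's X is made along the way, and its share lies between these two. At its fastest the solid in south gives 1.24 M in that time, less than the 1.5 M charged, so solid remains at the end, and X follows Q within 0.876 h, short against the time.

I therefore take an even feed and average over all ages. The mean fraction left of the excess is the part lost by the oldest X, divided by the rate times the time: 0.415. South then gets 45.2%.

North, at −25 °C, has a half-life of 118 d, far longer than the time, which is kinetic control: 99.3%.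

West, at 65 °C, has a constant of 0.0878 and a half-life of 4.49 s, far shorter than the time. That is thermodynamic control, so west sits at its rest share, 91.9%.

East, at 35 °C, has a constant of 0.894 and a half-life of 11.3 min, also far shorter than the time, so east gets 52.8%. My first place goes to north.

The forecast says 45.4% for south, 99.4% for north, 91.9% for west and 53% for east, with north first; for east it speaks of “a small lag in Z”.

The simulation gives 46.5% for south, 99.4% for north, 91.9% for west and 53.1% for east, with north first. South's share moves by 5 points at 2.08 d or at 3.01 d.

The neighbour is south with 0.60 M of J. With a feed lasting to the end, the fraction left stays 0.415 and the share is 45.2%. With the feed ending once the neighbour's solid has gone at its full starting rate, after 1.21 d, the youngest X is 1.29 d old and the share is 25.9%. The neighbour gives 38.0%, less than the first figure and more than the second, with J at 0% and Q at 53.1% of the J charged.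

The constants used here come from no measurement, and the outcome is calculated.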